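**Strategy.** The 1,10-epoxide is treated as the oxidation product of an (E)-C1=C10 olefin, so the ten-membered carbocycle (C1–C10) is closed at C9–C10 by an intramolecular nickel-catalysed reductive cross-electrophile coupling between the C10 alkenyl bromide and the primary C9 bromide beside the C8 silyl ether. The open-chain precursor already holds the trans-6,12-lactone ring, the 4Z olefin and the C3, C6, C7 and C8 stereocentres, set by an Evans succinate aldol, a CBS reduction and an asymmetric Nozaki–Hiyama–Kishi coupling. One operation gives the 1(10)E,4Z-germacradienolide core; α-methylenation, acylation at O8 and ring-controlled epoxidation of C1=C10 finish the target.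

Key step: step 13

Remark on the chemistry: positions are given in germacrane numbering (C1–C10 ring, C11–C13 lactone carbons, C14 on C10, C15 on C4); the C1–C10 epoxide of the target is trans, i.e. the epoxide of an (E)-olefin.

Step 1
Reactants: 1 but-2-yn-1-ol
Product: 2 (Z)-3-iodobut-2-en-1-ol
Conditions: Red-Al, THF, 0 °C → rt; then I2, −78 → 0 °C
Reagents that add atoms: iodine, II
Why: Alkoxide-directed trans-hydroalumination places aluminium on C3 in a five-membered alkenylalanate, and iodinolysis with retention gives the (Z)-iodoalkene that later fixes the 4Z olefin.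

Step 2
Reactants: 2 (Z)-3-iodobut-2-en-1-ol
Product: 3 (Z)-3-iodobut-2-enal
Conditions: MnO2, CH2Cl2, rt; used crude
Reagents that add atoms: none
Why: Neutral allylic oxidation with MnO2 should leave the Z geometry of the β-iodoenal untouched.

Step 3
Reactants: 4 (S)-4-benzyloxazolidin-2-one; 5 methyl 4-chloro-4-oxobutanoate
Product: 6 methyl 4-[(S)-4-benzyl-2-oxooxazolidin-3-yl]-4-oxobutanoate
Conditions: n-BuLi, THF, −78 °C; then 5, −78 → 0 °C
Reagents that add atoms: none
Why: N-Acylation of the lithiated oxazolidinone by the acid chloride is the standard preparation of an Evans imide, and the methyl ester is inert at this temperature.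

Step 4
Reactants: 6 succinate imide; 3 (Z)-3-iodobut-2-enal
Product: 8 (S)-4-benzyl-3-{[(2S,3S)-2-[(Z)-2-iodoprop-1-en-1-yl]-5-oxotetrahydrofuran-3-yl]carbonyl}oxazolidin-2-one, via syn-aldol hydroxy ester 7 (not isolated)
Conditions: Bu2BOTf, i-Pr2NEt, CH2Cl2, −78 → 0 °C; 3, −78 → 0 °C; pH 7 buffer, MeOH, H2O2; then PPTS (cat.), CH2Cl2, rt
Reagents that add atoms: none
Why: Evans syn-aldol through the (Z)-boron enolate and a Zimmerman–Traxler chair sets C6 and C7 under auxiliary control (aldehyde on the enolate face away from the benzyl group), and the γ-hydroxy ester then lactonises to the trans-lactone.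

Step 5
Reactants: 8 lactone imide
Product: 10 (2S,3S)-2-[(Z)-2-iodoprop-1-en-1-yl]-5-oxotetrahydrofuran-3-carboxylic acid, via peroxy acid 9 (not isolated)
Conditions: LiOH, H2O2, THF/H2O, 0 °C; then Na2SO3; HCl to pH 2
Reagents that add atoms: hydrogen peroxide, OO
Why: Lithium hydroperoxide cleaves the exocyclic imide carbonyl in preference to the γ-lactone, and sulfite reduces the peracid; no stereocentre is touched.

Step 6
Reactants: 10 lactone acid
Product: 13 (4S,5S)-4-(2-bromoacetyl)-5-[(Z)-2-iodoprop-1-en-1-yl]dihydrofuran-2(3H)-one, via acid chloride 11 (not isolated), via diazoketone 12 (not isolated)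
Conditions: (COCl)2, DMF (cat.), CH2Cl2, 0 °C → rt; CH2N2 (excess), Et2O, 0 °C; 48 % aq. HBr, 0 °C
Reagents that add atoms: diazomethane, C=[N+]=[N-]; hydrogen bromide, Br (oxalyl chloride, O=C(Cl)C(Cl)=O, puts Cl into 11 only)
Why: Acylation of diazomethane by the acid chloride and hydrobromination of the α-diazoketone (Nierenstein-type bromomethyl ketone synthesis) add C9 as CH2Br without base, so C7 should not epimerise.

Step 7
Reactants: 13 bromomethyl ketone
Product: 14 (4R,5S)-4-[(1S)-2-bromo-1-hydroxyethyl]-5-[(Z)-2-iodoprop-1-en-1-yl]dihydrofuran-2(3H)-one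
Conditions: (S)-Me-CBS (0.2 equiv), BH3·SMe2, THF, −20 °C; neutral work-up, used at once
Reagents that add atoms: none
Why: Corey–Bakshi–Shibata reduction sets C8 under reagent control, the (S)-oxazaborolidine delivering hydride to the face predicted by the acetophenone model with the ring carbon C7 as large and CH2Br as small group.

Step 8
Reactants: 14 bromohydrin
Product: 15 (4S,5S)-4-[(1S)-2-bromo-1-(triethylsilyloxy)ethyl]-5-[(Z)-2-iodoprop-1-en-1-yl]dihydrofuran-2(3H)-one
Conditions: TESOTf, 2,6-lutidine, CH2Cl2, −78 °C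
Reagents that add atoms: triethylsilyl triflate, CC[Si](CC)(CC)OS(=O)(=O)C(F)(F)F
Why: Silylation under weakly basic conditions caps O8 before it can close to an epoxide or translactonise.

Step 9
Reactants: 16 pent-3-yn-1-ol
Product: 17 (E)-4-bromopent-3-en-1-ol
Conditions: Cp2Zr(H)Cl (2.5 equiv), THF, rt → 40 °C; then NBS, 0 °C
Reagents that add atoms: N-bromosuccinimide, O=C1CCC(=O)N1Br
Why: Syn hydrozirconation with excess Schwartz reagent equilibrates zirconium to the methyl-bearing alkyne carbon, and bromination with retention gives the (E)-2-bromoalkene that defines the later 1(10)E olefin.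

Step 10
Reactants: 17 (E)-4-bromopent-3-en-1-ol
Product: 18 (E)-4-bromopent-3-enal
Conditions: Dess–Martin periodinane, NaHCO3, CH2Cl2, 0 °C → rt; used crude
Reagents that add atoms: none
Why: Buffered Dess–Martin oxidation should give the β,γ-unsaturated aldehyde without migration of the double bond.

Step 11
Reactants: 15 alkenyl iodide; 18 (E)-4-bromopent-3-enal (excess)
Product: 19 (4S,5R)-4-[(1S)-2-bromo-1-(triethylsilyloxy)ethyl]-5-[(1Z,3S,5E)-6-bromo-3-hydroxy-2-methylhepta-1,5-dien-1-yl]dihydrofuran-2(3H)-one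
Conditions: CrCl2, NiCl2 (cat.), Kishi chiral sulfonamide–oxazoline ligand (antipode that gives the 3S alcohol), Et3N, THF, rt
Reagents that add atoms: none
Why: In this asymmetric Nozaki–Hiyama–Kishi coupling nickel inserts into C–I much faster than into either C–Br bond, the alkenylchromium adds with retention of the Z geometry, and the ligand on chromium should set C3 under reagent control.

Step 12
Reactants: 19 allylic alcohol
Product: 20 (4S,5R)-4-[(1S)-2-bromo-1-(triethylsilyloxy)ethyl]-5-[(1Z,3S,5E)-6-bromo-3-(tert-butyldimethylsilyloxy)-2-methylhepta-1,5-dien-1-yl]dihydrofuran-2(3H)-one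
Conditions: TBSOTf, 2,6-lutidine, CH2Cl2, −78 → 0 °C
Reagents that add atoms: tert-butyldimethylsilyl triflate, CC(C)(C)[Si](C)(C)OS(=O)(=O)C(F)(F)F
Why: Standard silylation; TBS is chosen so that O3 stays protected when the TES group on O8 is removed.

Step 13
Reactants: 20 dibromide
Product: 21 (3S,6R,7S,8R,1(10)E,4Z)-3-(tert-butyldimethylsilyloxy)-8-(triethylsilyloxy)-13-norgermacra-1(10),4-dien-12,6-olide
Conditions: NiBr2·glyme (20 mol %), 4,4′-di-tert-butyl-2,2′-bipyridine (24 mol %), Mn powder, NaI, pyridine (cat.), DMA, 40 °C, syringe-pump addition of 20 to a final 2 mM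
Reagents that add atoms: none
Why: Ni(0)(dtbbpy) adds oxidatively to the C10 alkenyl bromide with retention, a Ni(I) species turns the primary C9 bromide (iodide after in-situ exchange) into the C9 radical, the tethered alkenyl–Ni(II) captures it, and C(sp2)–C(sp3) reductive elimination from Ni(III) forms C9–C10 while Mn regenerates Ni(0). The closest known reaction type is the nickel-catalysed reductive cross-electrophile coupling of alkenyl bromides with primary alkyl bromides, run here intramolecularly. The ten-membered carbocycle is closed in an endo sense at the alkenyl carbon (a macrocyclisation in which both chain ends become ring atoms), and no new stereocentre is formed. Cross- over homo-coupling is secured by the different activation modes of the two C–Br bonds (two-electron at sp2, radical at sp3), ring closure over oligomerisation by slow addition at high dilution and by the turn imposed by the trans-lactone and the 4Z olefin, and the E geometry by the stereoretentive oxidative addition. The β-silyloxy radical should not eliminate, and the lactone carries no methylene group yet, so no radical acceptor competes.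

Step 14
Reactants: 21 macrocyclic lactone
Product: 24 (3S,6R,7S,8R)-3-(tert-butyldimethylsilyloxy)-8-(triethylsilyloxy)germacra-1(10)E,4Z,11(13)-trien-12,6-olide, via Mannich base 22 (not isolated), via methiodide 23 (not isolated)
Conditions: LiHMDS, THF, −78 °C; CH2=NMe2+ I−, −78 → 0 °C; MeI, MeOH, rt; NaHCO3 (aq.), CH2Cl2, rt
Reagents that add atoms: Eschenmoser's salt, C=[N+](C)C.[I-] (methyl iodide, CI, puts CH3 into 23 only)
Why: Mannich reaction of the lactone enolate, N-methylation and E1cB loss of trimethylamine install C13 as the exocyclic methylene, H11 being the only hydrogen that can be lost.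

Step 15
Reactants: 24 bis-silyl ether
Product: 25 (3S,6R,7R,8R)-3-(tert-butyldimethylsilyloxy)-8-hydroxygermacra-1(10)E,4Z,11(13)-trien-12,6-olide
Conditions: PPTS, MeOH/CH2Cl2, 0 °C
Reagents that add atoms: none
Why: Mild acid methanolysis should remove the TES ether while the more hindered TBS ether at C3 survives.

Step 16
Reactants: 26 angelic acid
Product: 27 (Z)-2-methylbut-2-en-1-ol
Conditions: LiAlH4, Et2O, 0 °C → rt
Reagents that add atoms: none
Why: Hydride reduction of the acid gives the allylic alcohol without touching the trisubstituted Z olefin.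

Step 17
Reactants: 27 (Z)-2-methylbut-2-en-1-ol
Product: 28 [(2R,3S)-2,3-dimethyloxiran-2-yl]methanol
Conditions: Ti(Oi-Pr)4, D-(−)-diethyl tartrate, t-BuOOH, 4 Å MS, CH2Cl2, −20 °C
Reagents that add atoms: tert-butyl hydroperoxide, CC(C)(C)OO
Why: Sharpless asymmetric epoxidation with D-(−)-DET delivers oxygen to the face opposite to the one that gives (2S,3S)-epoxy alcohols from (E)-allylic alcohols with L-(+)-DET, and the trans methyl groups follow from the Z olefin.

Step 18
Reactants: 28 epoxy alcohol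
Product: 29 (2S,3S)-2,3-dimethyloxirane-2-carboxylic acid
Conditions: RuCl3·xH2O (cat.), NaIO4, CCl4/MeCN/H2O, rt
Reagents that add atoms: water, O
Why: Catalytic RuO4 oxidises the primary alcohol through the aldehyde hydrate to the glycidic acid without opening the epoxide; the C2 descriptor changes from R to S with no change in geometry.

Step 19
Reactants: 25 C8 alcohol; 29 epoxy acid
Product: 30 (3S,6R,7R,8R)-3-(tert-butyldimethylsilyloxy)-8-[(2S,3S)-2,3-dimethyloxirane-2-carbonyloxy]germacra-1(10)E,4Z,11(13)-trien-12,6-olide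
Conditions: DCC, DMAP, CH2Cl2, 0 °C → rt
Reagents that add atoms: none
Why: Steglich esterification acylates the only free hydroxyl with retention at C8, and the acid has no α-hydrogen, so it cannot epimerise.

Step 20
Reactants: 30 trienolide ester
Product: 31 (1R,3S,6R,7R,8R,10R)-3-(tert-butyldimethylsilyloxy)-1,10-epoxy-8-[(2S,3S)-2,3-dimethyloxirane-2-carbonyloxy]germacra-4Z,11(13)-dien-12,6-olide
Conditions: mCPBA (1.05 equiv), NaHCO3, CH2Cl2, 0 °C
Reagents that add atoms: mCPBA, OOC(=O)c1cccc(Cl)c1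
Why: Prilezhaev epoxidation should pick the electron-rich C1=C10 olefin over C4=C5 (two allylic C–O bonds, silyl ether) and the electron-poor methylene lactone, and peripheral attack on the exposed face of the (E)-olefin in the ten-membered ring should give the trans (1R,10R)-epoxide.

Step 21
Reactants: 31 silyl ether
Product: 32 CNP0268255.2
Conditions: TBAF, AcOH, THF, 0 °C → rt
Reagents that add atoms: none
Why: Buffered fluoride cleaves the TBS ether without acid, which would trigger transannular opening of the 1,10-epoxide.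

**Compound list**

1 | but-2-yn-1-ol | CC#CCO | starting material
2 | (Z)-3-iodobut-2-en-1-ol | C/C(I)=C/CO | intermediate
3 | (Z)-3-iodobut-2-enal | C/C(I)=C/C=O | intermediate
4 | (S)-4-benzyloxazolidin-2-one | O=C1N[C@@H](Cc2ccccc2)CO1 | starting material
5 | methyl 4-chloro-4-oxobutanoate | COC(=O)CCC(Cl)=O | starting material
6 | methyl 4-[(S)-4-benzyl-2-oxooxazolidin-3-yl]-4-oxobutanoate | COC(=O)CCC(=O)N1[C@@H](Cc2ccccc2)COC1=O | intermediate
7 | methyl (3S,4S,5Z)-3-{[(S)-4-benzyl-2-oxooxazolidin-3-yl]carbonyl}-4-hydroxy-6-iodohept-5-enoate (syn-aldol hydroxy ester) | COC(=O)C[C@H](C(=O)N1[C@@H](Cc2ccccc2)COC1=O)[C@H](O)/C=C(/C)I | intermediate (not isolated)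
8 | (S)-4-benzyl-3-{[(2S,3S)-2-[(Z)-2-iodoprop-1-en-1-yl]-5-oxotetrahydrofuran-3-yl]carbonyl}oxazolidin-2-one (trans-lactone) | O=C1C[C@H](C(=O)N2[C@@H](Cc3ccccc3)COC2=O)[C@@H](/C=C(/C)I)O1 | intermediate
9 | (2S,3S)-2-[(Z)-2-iodoprop-1-en-1-yl]-5-oxotetrahydrofuran-3-carboperoxoic acid | O=C1C[C@H](C(=O)OO)[C@@H](/C=C(/C)I)O1 | intermediate (not isolated)
10 | (2S,3S)-2-[(Z)-2-iodoprop-1-en-1-yl]-5-oxotetrahydrofuran-3-carboxylic acid | O=C1C[C@H](C(=O)O)[C@@H](/C=C(/C)I)O1 | intermediate
11 | (2S,3S)-2-[(Z)-2-iodoprop-1-en-1-yl]-5-oxotetrahydrofuran-3-carbonyl chloride | O=C1C[C@H](C(Cl)=O)[C@@H](/C=C(/C)I)O1 | intermediate (not isolated)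
12 | (4S,5S)-4-(2-diazoacetyl)-5-[(Z)-2-iodoprop-1-en-1-yl]dihydrofuran-2(3H)-one | O=C1C[C@H](C(=O)C=[N+]=[N-])[C@@H](/C=C(/C)I)O1 | intermediate (not isolated)
13 | (4S,5S)-4-(2-bromoacetyl)-5-[(Z)-2-iodoprop-1-en-1-yl]dihydrofuran-2(3H)-one | O=C1C[C@H](C(=O)CBr)[C@@H](/C=C(/C)I)O1 | intermediate
14 | (4R,5S)-4-[(1S)-2-bromo-1-hydroxyethyl]-5-[(Z)-2-iodoprop-1-en-1-yl]dihydrofuran-2(3H)-one | O=C1C[C@H]([C@H](O)CBr)[C@@H](/C=C(/C)I)O1 | intermediate
15 | (4S,5S)-4-[(1S)-2-bromo-1-(triethylsilyloxy)ethyl]-5-[(Z)-2-iodoprop-1-en-1-yl]dihydrofuran-2(3H)-one | O=C1C[C@H]([C@H](O[Si](CC)(CC)CC)CBr)[C@@H](/C=C(/C)I)O1 | intermediate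
16 | pent-3-yn-1-ol | CC#CCCO | starting material
17 | (E)-4-bromopent-3-en-1-ol | C/C(Br)=C\CCO | intermediate
18 | (E)-4-bromopent-3-enal | C/C(Br)=C\CC=O | intermediate
19 | (4S,5R)-4-[(1S)-2-bromo-1-(triethylsilyloxy)ethyl]-5-[(1Z,3S,5E)-6-bromo-3-hydroxy-2-methylhepta-1,5-dien-1-yl]dihydrofuran-2(3H)-one | O=C1C[C@H]([C@H](O[Si](CC)(CC)CC)CBr)[C@@H](/C=C(/C)[C@@H](O)C/C=C(\C)Br)O1 | intermediate
20 | (4S,5R)-4-[(1S)-2-bromo-1-(triethylsilyloxy)ethyl]-5-[(1Z,3S,5E)-6-bromo-3-(tert-butyldimethylsilyloxy)-2-methylhepta-1,5-dien-1-yl]dihydrofuran-2(3H)-one | O=C1C[C@H]([C@H](O[Si](CC)(CC)CC)CBr)[C@@H](/C=C(/C)[C@@H](O[Si](C)(C)C(C)(C)C)C/C=C(\C)Br)O1 | intermediate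
21 | (3S,6R,7S,8R,1(10)E,4Z)-3-(tert-butyldimethylsilyloxy)-8-(triethylsilyloxy)-13-norgermacra-1(10),4-dien-12,6-olide | C1C(=O)O[C@@H]2/C=C(/C)[C@@H](O[Si](C)(C)C(C)(C)C)C/C=C(\C)C[C@@H](O[Si](CC)(CC)CC)[C@@H]12 | intermediate
22 | 13-(dimethylamino)-11,13-dihydro derivative of 24 (Mannich base, C11 epimers) | CN(C)CC1C(=O)O[C@@H]2/C=C(/C)[C@@H](O[Si](C)(C)C(C)(C)C)C/C=C(\C)C[C@@H](O[Si](CC)(CC)CC)[C@@H]12 | intermediate (not isolated)
23 | trimethylammonium iodide of 22 (methiodide) | C[N+](C)(C)CC1C(=O)O[C@@H]2/C=C(/C)[C@@H](O[Si](C)(C)C(C)(C)C)C/C=C(\C)C[C@@H](O[Si](CC)(CC)CC)[C@@H]12.[I-] | intermediate (not isolated)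
24 | (3S,6R,7S,8R)-3-(tert-butyldimethylsilyloxy)-8-(triethylsilyloxy)germacra-1(10)E,4Z,11(13)-trien-12,6-olide | C=C1C(=O)O[C@@H]2/C=C(/C)[C@@H](O[Si](C)(C)C(C)(C)C)C/C=C(\C)C[C@@H](O[Si](CC)(CC)CC)[C@@H]12 | intermediate
25 | (3S,6R,7R,8R)-3-(tert-butyldimethylsilyloxy)-8-hydroxygermacra-1(10)E,4Z,11(13)-trien-12,6-olide | C=C1C(=O)O[C@@H]2/C=C(/C)[C@@H](O[Si](C)(C)C(C)(C)C)C/C=C(\C)C[C@@H](O)[C@@H]12 | intermediate
26 | angelic acid, (Z)-2-methylbut-2-enoic acid | C/C=C(/C)C(=O)O | starting material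
27 | (Z)-2-methylbut-2-en-1-ol | C/C=C(/C)CO | intermediate
28 | [(2R,3S)-2,3-dimethyloxiran-2-yl]methanol | OC[C@@]1(C)O[C@H]1C | intermediate
29 | (2S,3S)-2,3-dimethyloxirane-2-carboxylic acid | OC(=O)[C@@]1(C)O[C@H]1C | intermediate
30 | (3S,6R,7R,8R)-3-(tert-butyldimethylsilyloxy)-8-[(2S,3S)-2,3-dimethyloxirane-2-carbonyloxy]germacra-1(10)E,4Z,11(13)-trien-12,6-olide | C=C1C(=O)O[C@@H]2/C=C(/C)[C@@H](O[Si](C)(C)C(C)(C)C)C/C=C(\C)C[C@@H](OC(=O)[C@@]3(C)O[C@H]3C)[C@@H]12 | intermediate
31 | (1R,3S,6R,7R,8R,10R)-3-(tert-butyldimethylsilyloxy)-1,10-epoxy-8-[(2S,3S)-2,3-dimethyloxirane-2-carbonyloxy]germacra-4Z,11(13)-dien-12,6-olide | C=C1C(=O)O[C@@H]2/C=C(/C)[C@@H](O[Si](C)(C)C(C)(C)C)C[C@H]3O[C@]3(C)C[C@@H](OC(=O)[C@@]3(C)O[C@H]3C)[C@@H]12 | intermediate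
32 | CNP0268255.2, (1R,3S,6R,7R,8R,10R)-1,10-epoxy-3-hydroxy-8-[(2S,3S)-2,3-dimethyloxirane-2-carbonyloxy]germacra-4Z,11(13)-dien-12,6-olide | C=C1C(=O)O[C@@H]2/C=C(/C)[C@@H](O)C[C@H]3O[C@]3(C)C[C@@H](OC(=O)[C@@]3(C)O[C@H]3C)[C@@H]12 | target

**Step count.** Total: 21 steps. Longest linear sequence: 15 steps (steps 1, 2, 4–8, 11–15, 19–21).

**Steps most likely to fail**

1. Step 13 (macrocyclisation). The C9 radical may be reduced or the chains may couple between molecules faster than the strained ten-membered ring closes. Fallback: from 20, copper-catalysed borylation of the primary bromide (B2pin2, CuI, PPh3, LiOMe, DMF, rt) would give the alkyl pinacol boronate F1. A two-electron intramolecular B-alkyl Suzuki–Miyaura coupling with the alkenyl bromide (Pd(OAc)2, SPhos, K3PO4, toluene/H2O, 80 °C, high dilution) would then return to the route at 21.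

2. Step 20 (epoxidation). The ring may present the wrong face of C1=C10 to the peracid, or C4=C5 may compete. Fallback: from 30, a reagent-controlled Shi epoxidation with the D-fructose-derived ketone (Oxone, K2CO3, Bu4NHSO4, MeCN/dimethoxymethane/buffer, 0 °C), which gives (R,R)-epoxides from (E)-trisubstituted olefins, would lead to 31 with no new intermediate.

3. Step 11 (fragment coupling). Ligand control at C3 may be weak on this substrate. Fallback: from 15 and 18, an achiral CrCl2/NiCl2 coupling in DMSO would give 19 together with its C3 epimer, the (3R)-alcohol F2. Dess–Martin oxidation of the mixture would give the (Z)-enone F3, and reduction with (R)-Me-CBS and catecholborane at −78 °C (alkenyl as large group) would return to 19 as the (3S)-alcohol.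

**Further compounds**

F1 | step 13 | (4S,5R)-4-[(1R)-2-(4,4,5,5-tetramethyl-1,3,2-dioxaborolan-2-yl)-1-(triethylsilyloxy)ethyl]-5-[(1Z,3S,5E)-6-bromo-3-(tert-butyldimethylsilyloxy)-2-methylhepta-1,5-dien-1-yl]dihydrofuran-2(3H)-one | O=C1C[C@H]([C@H](O[Si](CC)(CC)CC)CB2OC(C)(C)C(C)(C)O2)[C@@H](/C=C(/C)[C@@H](O[Si](C)(C)C(C)(C)C)C/C=C(\C)Br)O1
F0 | step 20 | none | none
F2 | step 11 | (3R)-epimer of 19 | O=C1C[C@H]([C@H](O[Si](CC)(CC)CC)CBr)[C@@H](/C=C(/C)[C@H](O)C/C=C(\C)Br)O1
F3 | step 11 | (4S,5R)-4-[(1S)-2-bromo-1-(triethylsilyloxy)ethyl]-5-[(1Z,5E)-6-bromo-2-methyl-3-oxohepta-1,5-dien-1-yl]dihydrofuran-2(3H)-one | O=C1C[C@H]([C@H](O[Si](CC)(CC)CC)CBr)[C@@H](/C=C(/C)C(=O)C/C=C(\C)Br)O1
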